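**Plan**
- The retrosynthesis first removes the two MOM ethers and the two hydrogens at C2–C3, so the C2 stereocentre of target flavanone 15 is traced back to the flat flavone 12.
- Flavone 12 is then cut at three bonds around the C4 carbonyl carbon: C4a–C4, C4–C3 and O1–C2.
- The enabling feature is that C4 is a lone carbonyl carbon joining C4a of ring A (the carbon between the O1-bearing and the O5-bearing carbons) to the two-carbon unit C3–C2 that carries ring B. Ring A therefore enters as ortho-iodophenol 3, C4 as carbon monoxide 9, and C3–C2 with ring B as arylalkyne 8.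
- Forward: 3 comes from phloroglucinol in two steps and 8 from 3,5-dibromo-4-hydroxybenzaldehyde in three; their carbonylative union closes ring C, the only ring made.
- The single stereocentre, C2 (S), is set afterwards by a ligand-controlled copper hydride 1,4-reduction of C2=C3 and is carried through an acidic, base-free MOM removal.

Key step: step 6

Assumption: the copper hydride catalyst is taken to show on flavone 12 the facial preference known for β-substituted cyclohexenones, which points to the (S)-configured ligand for the (2S) product; if a first run shows the opposite sense, the (R)-ligand is used with no other change.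
Abbreviations: MOM = methoxymethyl; prenyl = 3-methylbut-2-en-1-yl.

**Step 1**
Reactants: 1 phloroglucinol
Product: 2 3,5-bis(methoxymethoxy)phenol
Conditions: MOMCl (2.0 equiv), K2CO3, acetone, 0 °C to rt; chromatography (mono- and tris-ethers recycled)
Reagents that add atoms: chloromethyl methyl ether (MOMCl), COCCl
Why: Williamson-type O-alkylation (MOM protection) of a threefold symmetric phenol, in which every bis-ether is the same compound, so two equivalents of the hard electrophile should give 2 as the main fraction, separable from the mono- and tris-ethers.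

**Step 2**
Reactants: 2 3,5-bis(methoxymethoxy)phenol
Product: 3 2-iodo-3,5-bis(methoxymethoxy)phenol
Conditions: NIS (1.0 equiv), CH2Cl2, −20 to 0 °C
Reagents that add atoms: N-iodosuccinimide, O=C1CCC(=O)N1I
Why: Electrophilic aromatic iodination of a strongly activated phenol, expected ortho to the free hydroxyl because C2/C6 are less crowded than C4 (which lies between two MOM ethers), are statistically doubled, and are reached by iodine delivered through the hydrogen bond from the phenol to the succinimide carbonyl.

**Step 3**
Reactants: 4 3,5-dibromo-4-hydroxybenzaldehyde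
Product: 5 3,5-dibromo-4-methoxybenzaldehyde
Conditions: MeI, K2CO3, DMF, rt
Reagents that add atoms: iodomethane, CI
Why: Williamson O-methylation of an acidic phenol whose phenoxide forms readily with carbonate and is alkylated by the small electrophile despite the two ortho bromines.

**Step 4**
Reactants: 5 3,5-dibromo-4-methoxybenzaldehyde; 6 tributyl(3-methylbut-2-en-1-yl)stannane
Product: 7 4-methoxy-3,5-bis(3-methylbut-2-en-1-yl)benzaldehyde
Conditions: 6 (2.6 equiv), Pd(PPh3)4 (5 mol%), DMF, 100 °C
Reagents that add atoms: none
Why: Twofold Stille coupling, in which the allyl group passes from tin to aryl-palladium and reductive elimination at the unsubstituted allyl terminus should give the linear prenyl arene, while the aldehyde is inert to the neutral stannane.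

**Step 5**
Reactants: 7 4-methoxy-3,5-bis(3-methylbut-2-en-1-yl)benzaldehyde
Product: 8 5-ethynyl-2-methoxy-1,3-bis(3-methylbut-2-en-1-yl)benzene
Conditions: dimethyl (1-diazo-2-oxopropyl)phosphonate, K2CO3, MeOH, 0 °C to rt
Reagents that add atoms: dimethyl (1-diazo-2-oxopropyl)phosphonate (Ohira–Bestmann reagent), CC(=O)C(=[N+]=[N-])P(=O)(OC)OC
Why: Seyferth–Gilbert homologation in its Ohira–Bestmann form, in which the diazomethylphosphonate anion made in the flask adds to the non-enolisable aldehyde and the resulting alkylidene carbene rearranges to the terminal alkyne under conditions mild enough for the prenyl groups.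

**Step 6**
Reactants: 3 2-iodo-3,5-bis(methoxymethoxy)phenol; 9 carbon monoxide; 8 5-ethynyl-2-methoxy-1,3-bis(3-methylbut-2-en-1-yl)benzene
Product: 12 5,7-bis(methoxymethoxy)-2-[4-methoxy-3,5-bis(3-methylbut-2-en-1-yl)phenyl]-4H-chromen-4-one, via ortho-hydroxyaryl ynone 10 (not isolated), via diethylamino enone 11 (not isolated)
Conditions: PdCl2(dppf) (5 mol%), CO (20 bar), Et2NH, 120 °C
Reagents that add atoms: none
Why: Zerovalent palladium, formed from PdCl2(dppf) under CO and amine, inserts into the C–I bond of 3, CO inserts to give an aroyl-palladium, and amine-assisted transfer of the alkynyl group of 8 followed by reductive elimination gives ynone 10 (bonds C4a–C4 and C4–C3). Diethylamine then adds to the ynone to give enaminone 11, and the ortho-hydroxyl attacks the amine-bearing carbon and expels the amine, which forms O1–C2. The closest known reaction type is the palladium-catalysed carbonylative Sonogashira coupling–annulation of ortho-iodophenols with terminal arylalkynes to flavones in a secondary amine. Ring C closes by a 6-endo-trig oxa-Michael addition–elimination on 11 (formally 6-endo-dig on 10), and no stereocentre is formed. The step needs CO insertion before alkynyl transfer, which the CO pressure, the absence of a copper co-catalyst and the electron-rich, doubly ortho-substituted aryl-palladium should secure, and it needs 6-endo closure in place of 5-exo-dig closure to an aurone, which the amine-adduct pathway secures. The iodine sits on the carbon between the free hydroxyl and a MOM ether, so the carbonyl can only be attached at C4a, and the trisubstituted prenyl alkenes are poor partners for acyl-palladium insertion and should stay untouched.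

**Step 7**
Reactants: 12 5,7-bis(methoxymethoxy)-2-[4-methoxy-3,5-bis(3-methylbut-2-en-1-yl)phenyl]-4H-chromen-4-one
Product: 14 (2S)-5,7-bis(methoxymethoxy)-2-[4-methoxy-3,5-bis(3-methylbut-2-en-1-yl)phenyl]-2,3-dihydro-4H-chromen-4-one, via silyl enol ether 13 (not isolated)
Conditions: Cu(OAc)2 (5 mol%), (S)-DTBM-SEGPHOS (5.5 mol%), (EtO)2MeSiH (3 equiv), toluene, 0 °C to rt; then 0.5 M HCl (aq)/THF, 0 °C
Reagents that add atoms: none
Why: Asymmetric copper hydride conjugate reduction, as established for β,β-disubstituted enones and 2-substituted chromones, in which the bisphosphine-bound copper hydride delivers hydride to one face of C2 under ligand control to make C2 (S), the copper enolate is silylated to enol ether 13 (which shields C4 from over-reduction and ring C from opening until the cold hydrolysis), and the unpolarised prenyl alkenes are not reduced.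

**Step 8**
Reactants: 14 (2S)-5,7-bis(methoxymethoxy)-2-[4-methoxy-3,5-bis(3-methylbut-2-en-1-yl)phenyl]-2,3-dihydro-4H-chromen-4-one
Product: 15 (2S)-5,7-dihydroxy-2-[4-methoxy-3,5-bis(3-methylbut-2-en-1-yl)phenyl]-2,3-dihydro-4H-chromen-4-one
Conditions: 3 M HCl (aq)/MeOH (1:5), 50 °C
Reagents that add atoms: none
Why: Acid-catalysed acetal exchange (MOM ether cleavage) in methanol, which spares the aryl methyl ether and the prenyl groups (no free ortho-phenol is present to cyclise onto them) and should leave C2 intact, since its loss would require base-promoted opening of ring C through the enolate.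

**Compound list**
1 | phloroglucinol (benzene-1,3,5-triol) | Oc1cc(O)cc(O)c1 | starting material
2 | 3,5-bis(methoxymethoxy)phenol | COCOc1cc(O)cc(OCOC)c1 | intermediate
3 | 2-iodo-3,5-bis(methoxymethoxy)phenol | COCOc1cc(O)c(I)c(OCOC)c1 | intermediate
4 | 3,5-dibromo-4-hydroxybenzaldehyde | O=Cc1cc(Br)c(O)c(Br)c1 | starting material
5 | 3,5-dibromo-4-methoxybenzaldehyde | COc1c(Br)cc(C=O)cc1Br | intermediate
6 | tributyl(3-methylbut-2-en-1-yl)stannane | CCCC[Sn](CCCC)(CCCC)CC=C(C)C | starting material
7 | 4-methoxy-3,5-bis(3-methylbut-2-en-1-yl)benzaldehyde | COc1c(CC=C(C)C)cc(C=O)cc1CC=C(C)C | intermediate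
8 | 5-ethynyl-2-methoxy-1,3-bis(3-methylbut-2-en-1-yl)benzene | C#Cc1cc(CC=C(C)C)c(OC)c(CC=C(C)C)c1 | intermediate
9 | carbon monoxide | [C-]#[O+] | starting material
10 | 1-[2-hydroxy-4,6-bis(methoxymethoxy)phenyl]-3-[4-methoxy-3,5-bis(3-methylbut-2-en-1-yl)phenyl]prop-2-yn-1-one | COCOc1cc(O)c(C(=O)C#Cc2cc(CC=C(C)C)c(OC)c(CC=C(C)C)c2)c(OCOC)c1 | intermediate
11 | (E)-3-(diethylamino)-1-[2-hydroxy-4,6-bis(methoxymethoxy)phenyl]-3-[4-methoxy-3,5-bis(3-methylbut-2-en-1-yl)phenyl]prop-2-en-1-one (drawn E; the push–pull alkene isomerises freely and its geometry is lost on ring closure) | COCOc1cc(O)c(C(=O)/C=C(/N(CC)CC)c2cc(CC=C(C)C)c(OC)c(CC=C(C)C)c2)c(OCOC)c1 | intermediate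
12 | 5,7-bis(methoxymethoxy)-2-[4-methoxy-3,5-bis(3-methylbut-2-en-1-yl)phenyl]-4H-chromen-4-one | COCOc1cc(OCOC)c2c(c1)oc(-c1cc(CC=C(C)C)c(OC)c(CC=C(C)C)c1)cc2=O | intermediate
13 | (2S)-4-{[diethoxy(methyl)silyl]oxy}-5,7-bis(methoxymethoxy)-2-[4-methoxy-3,5-bis(3-methylbut-2-en-1-yl)phenyl]-2H-chromene | COCOc1cc(OCOC)c2c(c1)O[C@H](c1cc(CC=C(C)C)c(OC)c(CC=C(C)C)c1)C=C2O[Si](C)(OCC)OCC | intermediate
14 | (2S)-5,7-bis(methoxymethoxy)-2-[4-methoxy-3,5-bis(3-methylbut-2-en-1-yl)phenyl]-2,3-dihydro-4H-chromen-4-one | COCOc1cc(OCOC)c2c(c1)O[C@H](c1cc(CC=C(C)C)c(OC)c(CC=C(C)C)c1)CC2=O | intermediate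
15 | (2S)-5,7-dihydroxy-2-[4-methoxy-3,5-bis(3-methylbut-2-en-1-yl)phenyl]-2,3-dihydro-4H-chromen-4-one | COc1c(CC=C(C)C)cc([C@@H]2CC(=O)c3c(O)cc(O)cc3O2)cc1CC=C(C)C | target

**Step count**
Total: 8 steps. Longest linear sequence: 6 steps (steps 3, 4, 5, 6, 7, 8).

**Steps most likely to fail**

1. Step 7. Hydride delivery to C2 may stall or show poor facial selectivity, because the β-carbon of this doubly donor-substituted vinylogous ester is weakly electrophilic and its two substituents (aryl group and ring oxygen) are less well differentiated than in alkyl-substituted chromones. Over-reduction at C4, or opening of ring C by β-elimination of the aryloxide from the copper enolate, may add to the loss. The fallback sets out from flavone 12 and returns at 14. An achiral copper hydride (Cu(OAc)2, 1,2-bis(diphenylphosphino)benzene, (EtO)2MeSiH, toluene, then dilute acid) should give racemic 5,7-bis(methoxymethoxy)-2-[4-methoxy-3,5-bis(3-methylbut-2-en-1-yl)phenyl]-2,3-dihydro-4H-chromen-4-one F1. Kinetic resolution by asymmetric transfer hydrogenation, a method established for racemic flavanones (RuCl[(R,R)-TsDPEN](p-cymene), HCO2H/Et3N, EtOAc, rt), should then reduce the (2R)-ketone to (2R,4R)-5,7-bis(methoxymethoxy)-2-[4-methoxy-3,5-bis(3-methylbut-2-en-1-yl)phenyl]chroman-4-ol F2. This catalyst antipode is expected to deliver hydride so as to give the (4R)-carbinol cis to the aryl group. The unreacted (2S)-ketone is 14, separated from F2 by chromatography.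

2. Step 6. Diethylamine may attack the aroyl-palladium (aminocarbonylation to the diethylamide). Alkynyl transfer may occur before CO insertion, followed by closure to a 2-arylbenzofuran. The ynone may close 5-exo to an aurone. Oxidative addition at the doubly ortho-substituted iodide may also be slow. The fallback builds the same ynone without palladium or CO; it sets out from alkyne 8 and returns at ynone 10, and from there at flavone 12. Ring A enters as commercial 2,4,6-trihydroxybenzaldehyde F3. MOMCl/i-Pr2NEt in CH2Cl2 leaves the chelated hydroxyl free and should give 2-hydroxy-4,6-bis(methoxymethoxy)benzaldehyde F4. Its lithium phenoxide (LiHMDS, THF, −78 °C) is treated with the lithium acetylide of 8 (n-BuLi) to give racemic 1-[2-hydroxy-4,6-bis(methoxymethoxy)phenyl]-3-[4-methoxy-3,5-bis(3-methylbut-2-en-1-yl)phenyl]prop-2-yn-1-ol F5. MnO2 in CH2Cl2 oxidises the benzylic, propargylic alcohol to ynone 10, which Et2NH in EtOH closes to 12 through 11, as in the second half of step 6.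

3. Step 4. Allyl transposition during transmetalation and reductive elimination may attach some prenyl groups through their tertiary carbon, and the second coupling next to the methoxy group may stop at the mono-prenyl stage. The fallback changes the coupling manifold to boron with the aldehyde masked; it sets out from 5 and returns at 7. Acetalisation (ethylene glycol, TsOH, toluene, reflux) should give 2-(3,5-dibromo-4-methoxyphenyl)-1,3-dioxolane F6. A twofold Suzuki–Miyaura coupling with prenylboronic acid pinacol ester follows (PdCl2(NHC)(3-chloropyridine), NHC = 1,3-bis[2,6-di(pentan-3-yl)phenyl]imidazol-2-ylidene, KOH (aq), THF, 70 °C). This catalyst type is known to couple 3,3-disubstituted allylboronates at the unsubstituted terminus, and the product should be 2-[4-methoxy-3,5-bis(3-methylbut-2-en-1-yl)phenyl]-1,3-dioxolane F7. Mild hydrolysis (PPTS, acetone/H2O) returns aldehyde 7.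

**Further compounds**
F1 | step 7 | racemic 5,7-bis(methoxymethoxy)-2-[4-methoxy-3,5-bis(3-methylbut-2-en-1-yl)phenyl]-2,3-dihydro-4H-chromen-4-one | COCOc1cc(OCOC)c2c(c1)OC(c1cc(CC=C(C)C)c(OC)c(CC=C(C)C)c1)CC2=O
F2 | step 7 | (2R,4R)-5,7-bis(methoxymethoxy)-2-[4-methoxy-3,5-bis(3-methylbut-2-en-1-yl)phenyl]chroman-4-ol | COCOc1cc(OCOC)c2c(c1)O[C@@H](c1cc(CC=C(C)C)c(OC)c(CC=C(C)C)c1)C[C@H]2O
F3 | step 6 | 2,4,6-trihydroxybenzaldehyde (commercial) | O=Cc1c(O)cc(O)cc1O
F4 | step 6 | 2-hydroxy-4,6-bis(methoxymethoxy)benzaldehyde | COCOc1cc(O)c(C=O)c(OCOC)c1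
F5 | step 6 | racemic 1-[2-hydroxy-4,6-bis(methoxymethoxy)phenyl]-3-[4-methoxy-3,5-bis(3-methylbut-2-en-1-yl)phenyl]prop-2-yn-1-ol | COCOc1cc(O)c(C(O)C#Cc2cc(CC=C(C)C)c(OC)c(CC=C(C)C)c2)c(OCOC)c1
F6 | step 4 | 2-(3,5-dibromo-4-methoxyphenyl)-1,3-dioxolane | COc1c(Br)cc(C2OCCO2)cc1Br
F7 | step 4 | 2-[4-methoxy-3,5-bis(3-methylbut-2-en-1-yl)phenyl]-1,3-dioxolane | COc1c(CC=C(C)C)cc(C2OCCO2)cc1CC=C(C)C
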